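Leftover transfer agent is what two chemists dispute over this flask.

the same everywhere: free monomer 0.40 M
- summer: transfer agent 0.040 M; initiator 20 mM; the very flask that is asked about, followed so far
- spring: transfer agent 0.040 M; initiator 40 mM; run made earlier
- flask: transfer agent 0.0400 M; initiator 20 mM; time 25 h

| run | time / h | monomer in chains / % | free monomer / % |
|---|---|---|---|
| summer | 0.833 | 0 | 98.5 |
| summer | 2.50 | 4.4 | 95.7 |
| summer | 5.00 | 8.9 | 90.0 |
| summer | 8.00 | 13.1 | 86.3 |
| summer | 10.0 | 16.6 | 82.7 |
| spring | 2.00 | 6.8 | 92.2 |
| spring | 6.00 | 19.1 | 76.9 |
| spring | 12.0 | 36.3 | 66.1 |
| spring | 20.0 | 44.2 | 56.1 |
| spring | 25.0 | 48.2 | 50.3 |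

(readings scatter by 1 percentage point)

- the average divides the monomer in chains by the number of chains begun, living and dead together
- the earlier runs do not show the number of chains; that part of a forecast is a guess

- average number of monomer units in a chain (chains begun, living or dead) at 25 h
- part of the free monomer that has reacted at 25 h

Both can use one count. Monomer units charged per initiator charged come to 20.0, the turnover ratio. Multiply it by the fraction of monomer in chains and you get turnovers, the units placed per initiator charged. In the summer run at 10.0 h that is 3.32.

The first chemist made the forecast. She expects the transfer agent to turn into chains, so chains are many and short. Her forecast is a chain length (degree of polymerisation) of 2.7 and 32% reacted, with “wide uncertainty if the agent is not fully consumed”.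

The second chemist looks at the early rates. Monomer entered chains 1.93 times faster in spring, which had twice the initiator and the same agent. So she holds that initiator begins chains, one at most from each, and that agent merely stops them. This is her reckoning, not the forecast's: on the forecast's conversion, she puts the chain length no lower than 6.40 turnovers. Neither can prove it, since the runs do not show the number of chains.

The flask gives a chain length of 26.3 with 29.2% reacted. The forecast's conversion stands, but its chain length is low by about ten times.

    free monomer + initiator → living end + monomer in chains (k = 1.10 × 10⁻⁴ M⁻¹ s⁻¹)
    free monomer + living end → monomer in chains + living end, rate k2*[living end]*[free monomer] (k = 0.00160 M⁻¹ s⁻¹)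
    living end + transfer agent → dead chain (kL = 4.00 × 10⁻⁴ M⁻¹ s⁻¹)
    initiator → spent initiator A (k = 1.40 × 10⁻⁴ s⁻¹)
    free monomer + initiator → spent initiator B (k = 3.50 × 10⁻⁵ M⁻¹ s⁻¹)
    monomer in chains → over-reaction product (k = 2.90 × 10⁻⁸ s⁻¹)

The flask's chain length lies above the second chemist's floor, and 92% of the flask's transfer agent is still there at 25.0 h. The first view describes the agent actually spent, which stands as dead chains, 0.792% of the monomer charge. With 28.8% of the monomer in chains, the flask's turnovers are 5.75, so its chain length is 4.58 times turnovers.

In the neighbour flask with 0.10 M of agent and the same initiator charge, 16.7% of the monomer in chains gives 3.33 turnovers, and that factor gives a chain length of 15.2. The computed chain length there is 15.2.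

(The numbers in the tables were generated by integration on assumed constants; scatter was added.)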